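**Strategy.** The epoxycyclohexene ring (C1 quaternary epoxide carbon, C2 epoxide CH, C3 CHOH, C4 bearing CH2OH, C5 alkene CH, C6 CHOH) is made by a Diels–Alder reaction that forms C1–C2 and C5–C6 at once. It exploits the 1,4-relation of the epoxide oxygen on C2 and alkene carbon C5: C2–C5 come from furan-3-ylmethanol, whose oxygen becomes the epoxide oxygen, and C1, C6 and the side-chain carbinol carbon from bromomalonaldehyde. A silicon tether joins the two as a silyl enol ether; cycloaddition gives an oxanorbornene with bromine anti to the bridge. Bridge opening, epoxide closure and a Stille coupling with a cyclised epoxygeraniol fragment finish the target.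

Key step: step 2

Remark: the sense of induction of the chiral boron Lewis acid in step 2 is assumed to follow that known for 2-bromoacrolein; if it proves opposite for the tethered substrate, the antipodal catalyst is used. Bicyclic intermediates are named with bicyclo[2.2.1] numbering, monocyclic ones with the ring numbering C1–C6 above; the SMILES define all configurations.

Step 1
Reactants: 1 furan-3-ylmethanol; 2 dichlorodi(propan-2-yl)silane; 3 bromomalonaldehyde (2-bromopropanedial, reacting as its enol)
Product: 5 (Z)-2-bromo-3-{[(furan-3-ylmethoxy)di(propan-2-yl)silyl]oxy}prop-2-enal, via chlorosilyl ether 4 (not isolated)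
Conditions: 2 (3 equiv), Et3N, CH2Cl2, −40 → 0 °C; excess 2 removed in vacuo; then 3, Et3N, CH2Cl2, 0 °C → rt
Reagents that add atoms: none
Why: Two successive O-silylations (silyl ether, then silyl enol ether of the acidic enol of 3); the enol ether should form with oxygen trans to the formyl group (extended vinylogous ester), which places bromine and the silyloxy group cis on the alkene.

Step 2
Reactants: 5 (Z)-2-bromo-3-{[(furan-3-ylmethoxy)di(propan-2-yl)silyl]oxy}prop-2-enal
Product: 6 silylene-bridged cycloadduct: 2-endo-bromo-7-oxabicyclo[2.2.1]hept-5-ene-2-exo-carbaldehyde whose 3-endo oxygen and 5-CH2O group are joined through Si(iPr)2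
Conditions: (R)-N-tosyltryptophan-derived B-butyl-1,3,2-oxazaborolidin-5-one (20 mol%), 4 Å MS, CH2Cl2, −78 → −20 °C
Reagents that add atoms: none
Why: Lewis acid-activated normal-demand [4+2] cycloaddition between the furan (its two α-carbons as diene termini) and the bromo-enal C=C, a type 2 intramolecular Diels–Alder reaction (tether on an inner diene carbon) of the kind known for silicon-tethered trienes and, bimolecularly, for furan with 2-bromoacrolein under this class of boron catalyst. The six-membered carbocycle is closed by the cycloaddition itself (C5–C6 and C1–C2 formed together, the furan oxygen becoming the 1,4-bridge), and the bridged seven-membered dioxasilepane follows from the tether. The four-atom tether can only reach when the silyloxy group on C6 is endo, so the Z-alkene places bromine endo and the formyl group exo, which fixes the relative configuration of C1, C2, C5 and C6, while the chiral Lewis acid bound to the aldehyde should select the enantiotopic face. The step needs regioselectivity (C6 to the furan carbon next to the substituent), which the tether length and the higher nucleophilicity of that α-carbon both favour, and cycloaddition in preference to addition–elimination at the β-silyloxy enal, which low temperature and the intramolecular concerted path should secure.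

Step 3
Reactants: 6 silylene-bridged cycloadduct
Product: 7 2-endo-bromo-3-endo-hydroxy-5-(hydroxymethyl)-7-oxabicyclo[2.2.1]hept-5-ene-2-exo-carbaldehyde
Conditions: HF·pyridine, pyridine, THF, 0 °C
Reagents that add atoms: none
Why: Fluoride cleavage of the dialkoxysilane (silyl ether cleavage) under weakly acidic conditions that should avoid retro-aldol of the β-hydroxy aldehyde; the tether has to go because it cannot span a later C4=C5 alkene.

Step 4
Reactants: 7 diol aldehyde
Product: 8 2-endo-bromo-3-endo-(tert-butyldimethylsilyloxy)-5-[(tert-butyldimethylsilyloxy)methyl]-7-oxabicyclo[2.2.1]hept-5-ene-2-exo-carbaldehyde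
Conditions: TBSOTf (2.4 equiv), 2,6-lutidine, CH2Cl2, −78 → 0 °C
Reagents that add atoms: tert-butyldimethylsilyl triflate, CC(C)(C)[Si](C)(C)OS(=O)(=O)C(F)(F)F
Why: Silyl triflate silylation of the primary and the hindered secondary alcohol; the aldehyde has no α-hydrogen and cannot give an enol ether.

Step 5
Reactants: 9 propyne; 10 hexabutyldistannane
Product: 11 (Z)-1,2-bis(tributylstannyl)prop-1-ene
Conditions: Pd(PPh3)4 (2 mol%), dioxane, 70 °C, sealed tube
Reagents that add atoms: none
Why: Palladium-catalysed syn-distannation of a terminal alkyne, which gives the Z-1,2-distannylalkene.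

Step 6
Reactants: 8 bis-TBS bromo aldehyde; 11 (Z)-1,2-bis(tributylstannyl)prop-1-ene
Product: 14 oxanorbornene 8 in which the formyl group has become (1Z)-CH(OTBS)–CH=C(CH3)SnBu3, via vinyllithium 12 (not isolated), via lithium alkoxide 13 (not isolated)
Conditions: 11, MeLi (0.95 equiv to 11), THF, −78 → −40 °C; then 8, −78 °C; then TBSOTf, −78 → 0 °C
Reagents that add atoms: tert-butyldimethylsilyl triflate, CC(C)(C)[Si](C)(C)OS(=O)(=O)C(F)(F)F
Why: Tin–lithium exchange at the less hindered terminal tin (as with cis-1,2-bis(tributylstannyl)ethylene) gives the Z-vinyllithium, which adds to the aldehyde; with C=O antiperiplanar to C–Br (Cornforth model) the nucleophile should enter on the bridgehead side because the exo hydrogen of the CH(OTBS) carbon flanks the other face, setting the carbinol centre as drawn, and the alkoxide is silylated before it can displace bromide.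

Step 7
Reactants: 14 TBS-protected bromo vinylstannane
Product: 15 bromohydrin: cyclohex-4-ene with C1 bearing Br and the stannyl side chain, C2–OH trans to Br, C3–OTBS trans to C2–OH, C4–CH2OTBS, C6–OTBS cis to C3–OTBS
Conditions: [Rh(cod)Cl]2 (5 mol%), dppf (12 mol%), Bu4NI (20 mol%), tBuMe2SiOH (5 equiv), THF, 70 °C
Reagents that add atoms: tert-butyldimethylsilanol, CC(C)(C)[Si](C)(C)O
Why: Rhodium-catalysed SN2′ ring opening of an oxabicyclic alkene by an oxygen nucleophile (Lautens-type; silanols serve as water surrogates): the bridgehead C–O bond remote from the electron-poor quaternary carbon should ionise and the silanol attack the unsubstituted allyl terminus anti to the departing oxygen, so C3–O is trans to C2–OH and the alkene moves to C4=C5.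

Step 8
Reactants: 15 bromohydrin
Product: 16 1,2-epoxide (oxygen trans to the side chain and to both ring silyloxy groups) carrying the (1Z)-CH(OTBS)–CH=C(CH3)SnBu3 chain on C1
Conditions: K2CO3, MeOH, 0 °C → rt
Reagents that add atoms: none
Why: Intramolecular Williamson closure (halohydrin to epoxide): the C2 alkoxide displaces the anti tertiary bromide with inversion at C1.

Step 9
Reactants: 17 geraniol
Product: 18 tert-butyl (2E)-3,7-dimethylocta-2,6-dien-1-yl carbonate
Conditions: Boc2O, DMAP (10 mol%), MeCN, rt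
Reagents that add atoms: di-tert-butyl dicarbonate, CC(C)(C)OC(=O)OC(=O)OC(C)(C)C
Why: DMAP-catalysed acylation of the primary allylic alcohol.

Step 10
Reactants: 18 tert-butyl geranyl carbonate
Product: 19 tert-butyl (2E)-5-[(2R)-3,3-dimethyloxiran-2-yl]-3-methylpent-2-en-1-yl carbonate
Conditions: D-fructose-derived Shi ketone (30 mol%), Oxone, K2CO3, Bu4NHSO4 (cat.), MeCN/dimethoxymethane/aq. borate buffer, 0 °C
Reagents that add atoms: Oxone (potassium peroxymonosulfate), [K+].OOS(=O)(=O)[O-]
Why: Shi asymmetric epoxidation (chiral dioxirane); the electron-rich distal alkene should react before the alkene deactivated by the allylic carbonate, and this ketone should give the R epoxide as at other prenyl termini.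

Step 11
Reactants: 19 (R)-epoxygeranyl tert-butyl carbonate
Product: 21 trans-fused 6-(tert-butyldimethylsilyloxy)-5,5,8a-trimethylhexahydro-4H-1,3-benzodioxin-2-one (6-O cis to the C4a–C4 bond), via hydroxy carbonate 20 (not isolated)
Conditions: BF3·OEt2 (0.5 equiv), CH2Cl2, −78 °C; then 2,6-lutidine, TBSOTf, −78 → 0 °C
Reagents that add atoms: tert-butyldimethylsilyl triflate, CC(C)(C)[Si](C)(C)OS(=O)(=O)C(F)(F)F
Why: Epoxide-initiated cation–olefin cyclisation through a chair transition state with anti addition across the E-alkene, the tertiary cation being trapped by the carbonate carbonyl with loss of isobutene; the epoxide carbon keeps its configuration and the two new centres follow from the chair (CH2O equatorial, cis to the secondary oxygen, trans to the tertiary C–O).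

Step 12
Reactants: 21 silylated cyclic carbonate
Product: 22 4-(tert-butyldimethylsilyloxy)-2-(hydroxymethyl)-1,3,3-trimethylcyclohexan-1-ol (CH2OH trans to the tertiary OH, cis to OTBS)
Conditions: K2CO3, MeOH, 40 °C
Reagents that add atoms: none
Why: Base-catalysed transesterification of the cyclic carbonate frees the primary and tertiary alcohols; the TBS ether is stable.

Step 13
Reactants: 22 diol
Product: 23 (1R,2R,5R)-5-(tert-butyldimethylsilyloxy)-2-hydroxy-2,6,6-trimethylcyclohexane-1-carbaldehyde
Conditions: TEMPO (10 mol%), PhI(OAc)2, CH2Cl2, rt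
Reagents that add atoms: none
Why: Oxoammonium (TEMPO) oxidation of the primary alcohol; the tertiary alcohol is inert and the neutral medium should avoid retro-aldol and epimerisation.

Step 14
Reactants: 23 β-hydroxy aldehyde
Product: 24 (1R,2R,4R)-4-(tert-butyldimethylsilyloxy)-2-[(E)-2-iodoethenyl]-1,3,3-trimethylcyclohexan-1-ol
Conditions: CrCl2 (8 equiv), CHI3 (3 equiv), dioxane/THF 6:1, 0 °C → rt
Reagents that add atoms: iodoform, IC(I)I
Why: Takai olefination, E-selective and tolerant of the free tertiary alcohol.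

Step 15
Reactants: 16 epoxy vinylstannane; 24 vinyl iodide
Product: 25 penta-TBS derivative of the target (all hydroxyls silylated except the tertiary one)
Conditions: Pd(PPh3)4 (10 mol%), CuTC (copper thiophene-2-carboxylate, 1.5 equiv), [NBu4][Ph2PO2] (1.5 equiv), DMF, rt
Reagents that add atoms: none
Why: Copper-assisted Stille cross-coupling at room temperature with retention of both alkene geometries, giving the 2Z,4E-diene; epoxide, tertiary alcohol and silyl ethers are inert.

Step 16
Reactants: 25 penta-TBS derivative of the target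
Product: 26 target
Conditions: TBAF, AcOH (1:1, excess), THF, 0 °C → 40 °C
Reagents that add atoms: none
Why: Fluoride cleavage of the five TBS ethers, buffered so that no alkoxide starts an epoxide (Payne) migration and no acid ionises the dienyl carbinol.

**Compound list**

1 | furan-3-ylmethanol | OCc1ccoc1 | starting material
2 | dichlorodi(propan-2-yl)silane | CC(C)[Si](Cl)(Cl)C(C)C | starting material
3 | bromomalonaldehyde | O=CC(Br)C=O | starting material
4 | chloro(furan-3-ylmethoxy)di(propan-2-yl)silane | CC(C)[Si](Cl)(OCc1ccoc1)C(C)C | intermediate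
5 | (Z)-2-bromo-3-{[(furan-3-ylmethoxy)di(propan-2-yl)silyl]oxy}prop-2-enal | O=C/C(Br)=C/O[Si](C(C)C)(C(C)C)OCc1ccoc1 | intermediate
6 | silylene-bridged 2-endo-bromo-7-oxabicyclo[2.2.1]hept-5-ene-2-exo-carbaldehyde (3-endo-O–Si(iPr)2–OCH2–C5) | O=C[C@@]1(Br)[C@H]2O[C@H](C(CO[Si](C(C)C)(C(C)C)O3)=C2)[C@@H]13 | intermediate
7 | 2-endo-bromo-3-endo-hydroxy-5-(hydroxymethyl)-7-oxabicyclo[2.2.1]hept-5-ene-2-exo-carbaldehyde | O=C[C@@]1(Br)[C@H]2O[C@H](C(CO)=C2)[C@@H]1O | intermediate
8 | bis-TBS ether of 7 | O=C[C@@]1(Br)[C@H]2O[C@H](C(CO[Si](C)(C)C(C)(C)C)=C2)[C@@H]1O[Si](C)(C)C(C)(C)C | intermediate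
9 | propyne | CC#C | starting material
10 | hexabutyldistannane | CCCC[Sn](CCCC)(CCCC)[Sn](CCCC)(CCCC)CCCC | starting material
11 | (Z)-1,2-bis(tributylstannyl)prop-1-ene | C/C(=C/[Sn](CCCC)(CCCC)CCCC)[Sn](CCCC)(CCCC)CCCC | intermediate
12 | (Z)-2-(tributylstannyl)prop-1-en-1-yllithium | C/C(=C/[Li])[Sn](CCCC)(CCCC)CCCC | intermediate
13 | lithium alkoxide from addition of 12 to 8 | CCCC[Sn](CCCC)(CCCC)/C(C)=C\[C@H](O[Li])[C@@]1(Br)[C@H]2O[C@H](C(CO[Si](C)(C)C(C)(C)C)=C2)[C@@H]1O[Si](C)(C)C(C)(C)C | intermediate
14 | tris-TBS bromo oxanorbornene with (1Z)-CH(OTBS)–CH=C(CH3)SnBu3 at C2 (exo) | CCCC[Sn](CCCC)(CCCC)/C(C)=C\[C@H](O[Si](C)(C)C(C)(C)C)[C@@]1(Br)[C@H]2O[C@H](C(CO[Si](C)(C)C(C)(C)C)=C2)[C@@H]1O[Si](C)(C)C(C)(C)C | intermediate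
15 | bromohydrin cyclohexene (C2–OH, C3–OTBS trans; C3/C6 OTBS cis) | CCCC[Sn](CCCC)(CCCC)/C(C)=C\[C@H](O[Si](C)(C)C(C)(C)C)[C@@]1(Br)[C@@H](O)[C@H](O[Si](C)(C)C(C)(C)C)C(CO[Si](C)(C)C(C)(C)C)=C[C@@H]1O[Si](C)(C)C(C)(C)C | intermediate
16 | tetra-TBS epoxycyclohexene vinylstannane | CCCC[Sn](CCCC)(CCCC)/C(C)=C\[C@H](O[Si](C)(C)C(C)(C)C)[C@]12O[C@H]1[C@H](O[Si](C)(C)C(C)(C)C)C(CO[Si](C)(C)C(C)(C)C)=C[C@@H]2O[Si](C)(C)C(C)(C)C | intermediate
17 | geraniol | CC(C)=CCC/C(C)=C/CO | starting material
18 | tert-butyl geranyl carbonate | CC(C)=CCC/C(C)=C/COC(=O)OC(C)(C)C | intermediate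
19 | tert-butyl (2E)-5-[(2R)-3,3-dimethyloxiran-2-yl]-3-methylpent-2-en-1-yl carbonate | CC1(C)O[C@@H]1CC/C(C)=C/COC(=O)OC(C)(C)C | intermediate
20 | trans-fused 6-hydroxy-5,5,8a-trimethylhexahydro-4H-1,3-benzodioxin-2-one | O=C1OC[C@@H]2C(C)(C)[C@H](O)CC[C@@]2(C)O1 | intermediate
21 | TBS ether of 20 | O=C1OC[C@@H]2C(C)(C)[C@H](O[Si](C)(C)C(C)(C)C)CC[C@@]2(C)O1 | intermediate
22 | 4-(tert-butyldimethylsilyloxy)-2-(hydroxymethyl)-1,3,3-trimethylcyclohexan-1-ol | OC[C@@H]1C(C)(C)[C@H](O[Si](C)(C)C(C)(C)C)CC[C@@]1(C)O | intermediate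
23 | (1R,2R,5R)-5-(tert-butyldimethylsilyloxy)-2-hydroxy-2,6,6-trimethylcyclohexane-1-carbaldehyde | O=C[C@@H]1C(C)(C)[C@H](O[Si](C)(C)C(C)(C)C)CC[C@@]1(C)O | intermediate
24 | (1R,2R,4R)-4-(tert-butyldimethylsilyloxy)-2-[(E)-2-iodoethenyl]-1,3,3-trimethylcyclohexan-1-ol | I/C=C/[C@@H]1C(C)(C)[C@H](O[Si](C)(C)C(C)(C)C)CC[C@@]1(C)O | intermediate
25 | penta-TBS derivative of the target | CC(=C/[C@H](O[Si](C)(C)C(C)(C)C)[C@]12O[C@H]1[C@H](O[Si](C)(C)C(C)(C)C)C(CO[Si](C)(C)C(C)(C)C)=C[C@@H]2O[Si](C)(C)C(C)(C)C)/C=C/[C@@H]1C(C)(C)[C@H](O[Si](C)(C)C(C)(C)C)CC[C@@]1(C)O | intermediate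
26 | target | CC(=C/[C@H](O)[C@]12O[C@H]1[C@H](O)C(CO)=C[C@@H]2O)/C=C/[C@@H]1C(C)(C)[C@H](O)CC[C@@]1(C)O | target

**Count.** Total: 16 steps. Longest linear sequence: 9 steps (1, 2, 3, 4, 6, 7, 8, 15, 16).

**Steps most likely to fail**

Step 2. The furan may attack the β-silyloxy enal by addition–elimination (loss of silanol) instead of cycloaddition, or the bridged transition state may stall the reaction. The fallback drops the tether and sets out from 1 and 3. Compound 1 is silylated (TBSCl, imidazole, DMF) to tert-butyl(furan-3-ylmethoxy)dimethylsilane F1. Compound 3 is O-silylated (TBSCl, Et3N, CH2Cl2) to (Z)-2-bromo-3-(tert-butyldimethylsilyloxy)prop-2-enal F2. F1 and F2 are combined in a bimolecular Diels–Alder reaction under the same class of chiral boron Lewis acid, relying on the exo-formyl preference of α-bromo enals and on the more nucleophilic furan carbon next to the substituent. The adduct is compound 8, where the route is rejoined; steps 3 and 4 fall away.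

Step 7. The rhodium catalyst may ionise the wrong bridgehead C–O bond, or the hindered trisubstituted alkene may not engage it. The fallback sets out from 14 and uses a ketone-triggered bridge opening instead:
- Hydroboration on the exo face (BH3·THF, 0 °C; then NaBO3) gives the C3 exo-alcohol F3.
- Dess–Martin oxidation gives the ketone F4.
- DBU in CH2Cl2 causes β-elimination of the bridging oxygen from the enolisable C4, and the freed C2 alkoxide displaces bromide, giving the epoxy enone F5.
- Luche reduction (NaBH4, CeCl3·7H2O, MeOH, −78 °C) should come from the epoxide face, because the C1 side chain and the C6 silyloxy group screen the other face, giving the trans epoxy alcohol F6.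
- TBSOTf and 2,6-lutidine then give 16, where the route is rejoined.

Step 6. Facial selectivity in the addition to the α-bromo aldehyde may be poor, giving the epimer at the side-chain carbinol. The fallback sets the centre by reagent-controlled reduction and sets out from 8. Addition of 12 with aqueous quench gives the epimeric alcohols F7. Dess–Martin oxidation gives the α-bromo enone F8. Reduction with a Me-CBS oxazaborolidine and catecholborane (enantiomer chosen with the quaternary carbon as the large group) gives the single alcohol F9. Silylation (TBSOTf, 2,6-lutidine) gives 14, where the route is rejoined.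

**Further compounds**

F1 | step 2 | tert-butyl(furan-3-ylmethoxy)dimethylsilane | CC(C)(C)[Si](C)(C)OCc1ccoc1
F2 | step 2 | (Z)-2-bromo-3-(tert-butyldimethylsilyloxy)prop-2-enal | CC(C)(C)[Si](C)(C)O/C=C(\Br)C=O
F3 | step 7 | 6-exo-hydroxy-7-oxanorbornane from hydroboration of 14 | CCCC[Sn](CCCC)(CCCC)/C(C)=C\[C@H](O[Si](C)(C)C(C)(C)C)[C@@]1(Br)[C@H]2O[C@H]([C@@H](CO[Si](C)(C)C(C)(C)C)[C@@H]2O)[C@@H]1O[Si](C)(C)C(C)(C)C
F4 | step 7 | 7-oxanorbornan-6-one from F3 | CCCC[Sn](CCCC)(CCCC)/C(C)=C\[C@H](O[Si](C)(C)C(C)(C)C)[C@@]1(Br)[C@H]2O[C@H]([C@@H](CO[Si](C)(C)C(C)(C)C)C2=O)[C@@H]1O[Si](C)(C)C(C)(C)C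
F5 | step 7 | 1,2-epoxy-cyclohex-4-en-3-one (epoxy enone) | CCCC[Sn](CCCC)(CCCC)/C(C)=C\[C@H](O[Si](C)(C)C(C)(C)C)[C@]12O[C@H]1C(=O)C(CO[Si](C)(C)C(C)(C)C)=C[C@@H]2O[Si](C)(C)C(C)(C)C
F6 | step 7 | trans epoxy alcohol (free C3–OH) | CCCC[Sn](CCCC)(CCCC)/C(C)=C\[C@H](O[Si](C)(C)C(C)(C)C)[C@]12O[C@H]1[C@H](O)C(CO[Si](C)(C)C(C)(C)C)=C[C@@H]2O[Si](C)(C)C(C)(C)C
F7 | step 6 | side-chain carbinol, epimer mixture | CCCC[Sn](CCCC)(CCCC)/C(C)=C\C(O)[C@@]1(Br)[C@H]2O[C@H](C(CO[Si](C)(C)C(C)(C)C)=C2)[C@@H]1O[Si](C)(C)C(C)(C)C
F8 | step 6 | α-bromo enone | CCCC[Sn](CCCC)(CCCC)/C(C)=C\C(=O)[C@@]1(Br)[C@H]2O[C@H](C(CO[Si](C)(C)C(C)(C)C)=C2)[C@@H]1O[Si](C)(C)C(C)(C)C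
F9 | step 6 | side-chain carbinol, single epimer | CCCC[Sn](CCCC)(CCCC)/C(C)=C\[C@H](O)[C@@]1(Br)[C@H]2O[C@H](C(CO[Si](C)(C)C(C)(C)C)=C2)[C@@H]1O[Si](C)(C)C(C)(C)C
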